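**Retrosynthetic overview**
- The acetate is installed last, on the free primary alcohol obtained by hydrogenolysis of a benzyl ether that protects the chain end through all basic and electrophilic steps.
- The α-methoxy-γ-pyranone comes from regioselective O-methylation (MeOTf) of a 4-hydroxy-2-pyranone.
- That 4-hydroxy-2-pyranone is the only ring of the route; it is closed late by DBU lactonisation of a β,δ-diketo ester, itself made by oxidation of a δ-hydroxy-β-keto ester.
- Key C–C bond (C2–C3 of the pyranone in the target): intermolecular aldol addition of the dianion of methyl 2-methyl-3-oxopentanoate to 12-(benzyloxy)dodecanal.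
- Fragments: the keto ester from methyl 3-oxopentanoate and MeI; the aldehyde from dodecane-1,12-diol by monobenzylation and oxidation.

Assumption: the target has no stereocentre and is achiral, so no enantiocontrol is needed; the sp3 centres of 2, 7 and 8 are carried as stereoisomer mixtures because all of them become sp2 by step 6.

**Route**

Step 1
Reactants: 1 methyl 3-oxopentanoate
Product: 2 methyl 2-methyl-3-oxopentanoate (racemic)
Conditions: MeI (1.05 equiv), K2CO3, acetone, reflux
Reagents that add atoms: iodomethane CI
Why: The doubly activated C2–H is deprotonated by K2CO3 and the enolate is C-methylated by SN2 (β-keto ester alkylation), one equivalent of MeI limiting dialkylation.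

Step 2
Reactants: 3 dodecane-1,12-diol
Product: 4 12-(benzyloxy)dodecan-1-ol
Conditions: 3 (3 equiv), NaH (1 equiv), BnBr (1 equiv), TBAI (cat.), THF/DMF, 0 °C → rt
Reagents that add atoms: benzyl bromide BrCc1ccccc1
Why: Williamson ether synthesis in which the threefold excess of the symmetrical diol makes the mono-ether the main product, the polar excess diol being recovered.

Step 3
Reactants: 4 12-(benzyloxy)dodecan-1-ol
Product: 5 12-(benzyloxy)dodecanal
Conditions: TEMPO (10 mol%), PhI(OAc)2 (1.1 equiv), CH2Cl2, rt
Reagents that add atoms: none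
Why: The TEMPO/oxoammonium oxidation of a primary alcohol stops at the aldehyde under anhydrous conditions and leaves the benzyl ether untouched.

Step 4
Reactants: 2 methyl 2-methyl-3-oxopentanoate; 5 12-(benzyloxy)dodecanal
Product: 7 methyl 16-(benzyloxy)-5-hydroxy-2,4-dimethyl-3-oxohexadecanoate (diastereomer mixture), via ketoester dianion 6 (not isolated)
Conditions: 2 (1.3 equiv), NaH, THF, 0 °C; n-BuLi, 0 °C; then 5, −78 °C; 1 M HCl quench
Reagents that add atoms: sodium hydride [Na+].[H-]; n-butyllithium [Li]CCCC (Na and Li enter only 6 and are lost on the acid quench; 7 keeps no reagent atom)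
Why: In this β-keto ester dianion (Weiler) aldol addition the more basic terminal γ-carbanion of 6 adds to the aldehyde far faster than the stabilised α-site, and the three new stereocentres form as a mixture that does not matter because all are planarised in steps 5 and 6.

Step 5
Reactants: 7 methyl 16-(benzyloxy)-5-hydroxy-2,4-dimethyl-3-oxohexadecanoate
Product: 8 methyl 16-(benzyloxy)-2,4-dimethyl-3,5-dioxohexadecanoate (keto/enol and stereoisomer mixture)
Conditions: Dess–Martin periodinane (1.5 equiv), CH2Cl2, rt; crude product used directly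
Reagents that add atoms: none
Why: Dess–Martin oxidation converts the β-hydroxy ketone into the 1,3-diketone under neutral conditions without retro-aldol cleavage, the ether and ester being inert.

Step 6
Reactants: 8 methyl 16-(benzyloxy)-2,4-dimethyl-3,5-dioxohexadecanoate
Product: 9 6-[11-(benzyloxy)undecyl]-4-hydroxy-3,5-dimethyl-2H-pyran-2-one
Conditions: DBU (2 equiv), toluene, 60 °C; 1 M HCl wash
Reagents that add atoms: none
Why: DBU enolises the 3,5-diketone and the C5 enol oxygen attacks the methyl ester (6-exo-trig lactonisation), loss of methanol and tautomerisation giving the stabilised 4-hydroxy-2-pyranone.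

Step 7
Reactants: 9 6-[11-(benzyloxy)undecyl]-4-hydroxy-3,5-dimethyl-2H-pyran-2-one
Product: 11 2-[11-(benzyloxy)undecyl]-6-methoxy-3,5-dimethyl-4H-pyran-4-one, via pyrylium triflate 10 (not isolated)
Conditions: MeOTf (1.5 equiv), CH2Cl2, 0 °C → rt; then sat. aq. NaHCO3
Reagents that add atoms: methyl trifluoromethanesulfonate COS(=O)(=O)C(F)(F)F
Why: Hard O-methylation of the neutral hydroxypyranone occurs at its most basic site, the lactone carbonyl oxygen, giving the 4-hydroxy-2-methoxypyrylium salt, whose deprotonation on basic work-up yields the α-methoxy-γ-pyranone and not the 4-methoxy-2-pyranone.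

Step 8
Reactants: 11 2-[11-(benzyloxy)undecyl]-6-methoxy-3,5-dimethyl-4H-pyran-4-one
Product: 12 2-(11-hydroxyundecyl)-6-methoxy-3,5-dimethyl-4H-pyran-4-one
Conditions: H2 (1 atm), 10% Pd/C, EtOAc, rt, stopped at full conversion
Reagents that add atoms: none
Why: Catalytic hydrogenolysis cleaves the benzylic C–O bond quickly at 1 atm, while the fully substituted, electron-rich pyranone ring is expected to be reduced much more slowly under these mild conditions.

Step 9
Reactants: 12 2-(11-hydroxyundecyl)-6-methoxy-3,5-dimethyl-4H-pyran-4-one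
Product: 13 11-(6-methoxy-3,5-dimethyl-4-oxo-4H-pyran-2-yl)undecyl acetate
Conditions: Ac2O, pyridine, DMAP (cat.), CH2Cl2, 0 °C → rt
Reagents that add atoms: acetic anhydride CC(=O)OC(C)=O
Why: DMAP-catalysed O-acylation (nucleophilic catalysis) of the unhindered primary alcohol is fast and the pyranone offers no acylable site.

**Compound list**
1 | methyl 3-oxopentanoate | CCC(=O)CC(=O)OC | starting material
2 | methyl 2-methyl-3-oxopentanoate (racemic) | CCC(=O)C(C)C(=O)OC | intermediate
3 | dodecane-1,12-diol | OCCCCCCCCCCCCO | starting material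
4 | 12-(benzyloxy)dodecan-1-ol | OCCCCCCCCCCCCOCc1ccccc1 | intermediate
5 | 12-(benzyloxy)dodecanal | O=CCCCCCCCCCCCOCc1ccccc1 | intermediate
6 | sodium lithium dianion of methyl 2-methyl-3-oxopentanoate (not isolated) | [Na+].[Li+].C[CH-]C(=O)[C-](C)C(=O)OC | intermediate
7 | methyl 16-(benzyloxy)-5-hydroxy-2,4-dimethyl-3-oxohexadecanoate (diastereomer mixture) | COC(=O)C(C)C(=O)C(C)C(O)CCCCCCCCCCCOCc1ccccc1 | intermediate
8 | methyl 16-(benzyloxy)-2,4-dimethyl-3,5-dioxohexadecanoate (stereoisomer mixture) | COC(=O)C(C)C(=O)C(C)C(=O)CCCCCCCCCCCOCc1ccccc1 | intermediate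
9 | 6-[11-(benzyloxy)undecyl]-4-hydroxy-3,5-dimethyl-2H-pyran-2-one | O=c1oc(CCCCCCCCCCCOCc2ccccc2)c(C)c(O)c1C | intermediate
10 | 2-[11-(benzyloxy)undecyl]-4-hydroxy-6-methoxy-3,5-dimethylpyrylium trifluoromethanesulfonate (not isolated) | COc1[o+]c(CCCCCCCCCCCOCc2ccccc2)c(C)c(O)c1C.[O-]S(=O)(=O)C(F)(F)F | intermediate
11 | 2-[11-(benzyloxy)undecyl]-6-methoxy-3,5-dimethyl-4H-pyran-4-one | COc1oc(CCCCCCCCCCCOCc2ccccc2)c(C)c(=O)c1C | intermediate
12 | 2-(11-hydroxyundecyl)-6-methoxy-3,5-dimethyl-4H-pyran-4-one | COc1oc(CCCCCCCCCCCO)c(C)c(=O)c1C | intermediate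
13 | 11-(6-methoxy-3,5-dimethyl-4-oxo-4H-pyran-2-yl)undecyl acetate (achiral) | COc1oc(CCCCCCCCCCCOC(C)=O)c(C)c(=O)c1C | target

**Step count and risks**
Total step count: 9. Longest linear sequence: 8 steps (3 → 13, steps 2–9); the keto ester branch (step 1) joins at step 4.

The three steps most likely to fail:

Step 7 (regioselectivity of the O-methylation; the isomeric 4-methoxy-2-pyranone may form). The fallback sets out from 8 and comes back to the route at 11. The β,δ-diketo ester 8 is cyclodehydrated directly with PPh3/CCl4 in THF (rt → reflux, Appel-type activation). One oxygen is removed as the phosphine oxide, and the methoxy group of the ester is kept as the 6-OMe of the γ-pyranone. Compounds 9 and 10 are bypassed and no methylation is needed. No new compound is made on this way (F0).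

Step 4 (dianion aldol; aldehyde enolisation or retro-aldol could lower the yield, and the product must survive step 5). The fallback sets out from 5 and comes back to the route at 8. Pinnick oxidation of 5 (NaClO2, NaH2PO4, 2-methyl-2-butene, t-BuOH/H2O) gives 12-(benzyloxy)dodecanoic acid F1. CDI in CH2Cl2 converts it into 1-[12-(benzyloxy)dodecanoyl]-1H-imidazole F2 (not isolated), which with MeNHOMe·HCl gives the Weinreb amide 12-(benzyloxy)-N-methoxy-N-methyldodecanamide F3. The dianion 6 (2.2 equiv, THF, −78 → 0 °C) is then C-acylated at its γ-carbon by F3 in a Claisen-type condensation, the chelated tetrahedral adduct preventing over-addition. Quenching with 1 M HCl gives 8 directly, so steps 4 and 5 are both replaced.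

Step 8 (hydrogenolysis next to the pyranone; ring reduction is possible). The fallback sets out from 8 and comes back to the route at 13, removing the benzyl group before any pyranone exists. Hydrogenolysis of 8 (H2, Pd/C, EtOAc) gives methyl 16-hydroxy-2,4-dimethyl-3,5-dioxohexadecanoate F4. Ac2O/pyridine at 0 °C without DMAP acetylates the primary alcohol to methyl 16-acetoxy-2,4-dimethyl-3,5-dioxohexadecanoate F5. DBU in toluene at 60 °C over 4 Å sieves (to trap methanol) closes the ring to 11-(4-hydroxy-3,5-dimethyl-2-oxo-2H-pyran-6-yl)undecyl acetate F6. MeOTf in CH2Cl2 then gives 2-(11-acetoxyundecyl)-4-hydroxy-6-methoxy-3,5-dimethylpyrylium trifluoromethanesulfonate F7 (not isolated), and NaHCO3 work-up gives 13. The acetate is inert to MeOTf, and steps 8 and 9 are not needed.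

**Further compounds**
F0 | step 7 | none | none
F1 | step 4 | 12-(benzyloxy)dodecanoic acid | OC(=O)CCCCCCCCCCCOCc1ccccc1
F2 | step 4 | 1-[12-(benzyloxy)dodecanoyl]-1H-imidazole | O=C(CCCCCCCCCCCOCc1ccccc1)n1ccnc1
F3 | step 4 | 12-(benzyloxy)-N-methoxy-N-methyldodecanamide | CON(C)C(=O)CCCCCCCCCCCOCc1ccccc1
F4 | step 8 | methyl 16-hydroxy-2,4-dimethyl-3,5-dioxohexadecanoate | COC(=O)C(C)C(=O)C(C)C(=O)CCCCCCCCCCCO
F5 | step 8 | methyl 16-acetoxy-2,4-dimethyl-3,5-dioxohexadecanoate | COC(=O)C(C)C(=O)C(C)C(=O)CCCCCCCCCCCOC(C)=O
F6 | step 8 | 11-(4-hydroxy-3,5-dimethyl-2-oxo-2H-pyran-6-yl)undecyl acetate | CC(=O)OCCCCCCCCCCCc1oc(=O)c(C)c(O)c1C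
F7 | step 8 | 2-(11-acetoxyundecyl)-4-hydroxy-6-methoxy-3,5-dimethylpyrylium trifluoromethanesulfonate | CC(=O)OCCCCCCCCCCCc1[o+]c(OC)c(C)c(O)c1C.[O-]S(=O)(=O)C(F)(F)F
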